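Count this flask's time in one unit, the half-life of the reaction, rather than in hours.

- beta: left-handed substrate 0.081 M; right-handed substrate 0.081 M; partner 2 equiv; free catalyst 7.3 mol%; impurity 3.4 mM; the very flask that is asked about, followed so far
- flask: left-handed substrate 0.081 M; partner 2.00 equiv; free catalyst 7.3 mol%; impurity 3.4 mM; right-handed substrate 0.081 M; time 30 h

- beta (time / h: left-handed product / %, right-handed product / %): 0.250: 2.0, 0.9; 0.500: 4.6, 1.4; 0.833: 6.3, 2.5; 1.33: 10.3, 4.8; 2.00: 12.6, 6.1; 4.00: 22.8, 9.9

(each reading ± 0.5 percentage points)

- left-handed product and right-handed product together, in percent of the left-handed substrate and right-handed substrate charged together, at 30 h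
- excess of left-handed product over right-handed product in the product at 30 h
- whether the exchange between left-handed substrate and right-handed substrate keeps pace with the reaction: how far the product's excess at 30 h gets from its value without exchange to its value with instant exchange (above 80% keeps pace, below 20% hardly takes part, else lags behind)

- free catalyst is single-handed; left-handed substrate and right-handed substrate are mirror images of each other, charged as a racemate, each of them at the stated concentration
- an excess is the difference of the two amounts in percent of their sum
- an excess is below zero if the other one leads

Apply the bench rule first: each half-life halves what is left. The beta run has reacted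

x = 32.7% at 4.00 h,

and by that rule this reading gives 94.9% at 30 h. The rule needs a pseudo-first-order flask, with the partner far in excess. Here, though, the ratio of c(partner) to c(left-handed substrate) + c(right-handed substrate) is 1.00, so c(partner) falls in step with the substrates. If the rate is first order in partner and first order in substrate, with the free catalyst steady, it follows the square of what is left, and each half-life lasts twice the one before. Reckon again for that order:

τ = t(1 − x)/x = 8.23 h

y = t/(t + τ) = 78.5%

Take τ, the second-order half-life read from the beta run, as a reading; the reading at 2.00 h gives 8.70 h.

For the excess, test the beta run itself. Without exchange, the left-handed substrate in the beta run would stand at 0.678 of the right-handed substrate by 4.00 h, and the ratio of new products would sink. Yet the ratio of products formed after 2.00 h reads 2.68, higher than the 2.07 before it, roughly, given a scatter of 0.5 percentage points on each reading. So reckon that exchange keeps pace, with the excess staying near the 39.4% read at 4.00 h.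

The forecast gives 76% (66% to 84%) of product and an excess of 28% (18% to 41%), and says “I expect an intermediate value, so exchange lags behind”, which parts from the reckoning above on excess and pace.

The flask gives 77.2% with an excess of 38.8%, and exchange keeps pace, 98% of the way to instant exchange. The substrates left at 30.0 h show an excess of right-handed over left-handed of 0.201%.

    partner + free catalyst + left-handed substrate → free catalyst + left-handed product (k = 0.110 /M²/s)
    partner + free catalyst + right-handed substrate → free catalyst + right-handed product (k = 0.0480 /M²/s)
    left-handed substrate ⇌ right-handed substrate (k = 6.80 × 10⁻⁴ /s)
    free catalyst + impurity → spent catalyst A (k = 0.970 /M/s)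
    free catalyst → spent catalyst B (k = 5.40 × 10⁻⁷ /s)

Under exchange alone, an excess between the two substrates halves in 0.142 h, so one τ holds 58.0 such half-lives. Carry τ to the neighbour flask with 1.20 equiv of partner, where c(partner) starts at β = 0.600 of the substrates:

E = exp((1 − β)t/τ) = 4.30

x = β(E − 1)/(E − β) = 53.5%

That neighbour flask gave 52.7%.

All runs come from a simulation on assumed constants, noise included.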